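**Strategy.** Numbering: enone ring C1 (C=O) to C6, with the acid chain on C2 and the cyclohexyl ring (C1′–C6′) on C3. Everything rests on the C1′–C3 bond: the quaternary carbon C1′ carries one exocyclic carbon, so the trimethylcyclohexane can come from a cycloheptene whose extra ring carbon is expelled as C3. The key step, a Lewis-acid Meinwald rearrangement, converts the enantioenriched epoxide of 1,6,6-trimethylcycloheptene into (S)-1,3,3-trimethylcyclohexane-1-carbaldehyde: one 1,2-shift contracts the ring, turns the epoxide C–O stereocentre into the all-carbon quaternary centre and delivers C3 as an aldehyde. The enone is then annulated onto C3 (Mukaiyama–Michael, aldol), followed by catalyst-controlled hydroxymethylation at C6 and formic acid.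

Key step: step 5

Remark: the facial sense of the Shi epoxidation (step 4) is assigned from the spiro transition-state model; the ligand antipode in step 12 must be fixed by a model experiment, since the catalyst alone controls that centre.
Remark: (2R)-4-methoxy-2-methyl-4-oxobutanoic acid and both antipodes of the fructose-derived epoxidation ketone are taken as commercially available.

Step 1
Reactants: 1 mesityl oxide (4-methylpent-3-en-2-one); 2 5-bromopent-1-ene
Product: 4 4,4-dimethylnon-8-en-2-one, via pent-4-enylmagnesium bromide 3 (not isolated)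
Conditions: 2, Mg, THF, rt; then CuI (10 mol%), 1, THF, −30 → 0 °C; aq. NH4Cl
Reagents that add atoms: none
Why: Copper-catalysed conjugate addition of a primary Grignard reagent to a β,β-disubstituted enone is a standard way to build a gem-dimethyl quaternary carbon, and no stereocentre is formed.

Step 2
Reactants: 4 4,4-dimethylnon-8-en-2-one
Product: 5 2,4,4-trimethylnona-1,8-diene
Conditions: Ph3PCH3Br, KOtBu, THF, 0 °C → rt
Reagents that add atoms: methyltriphenylphosphonium bromide, C[P+](c1ccccc1)(c1ccccc1)c1ccccc1.[Br-]
Why: Wittig methylenation of an unhindered methyl ketone; no stereocentre is formed.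

Step 3
Reactants: 5 2,4,4-trimethylnona-1,8-diene
Product: 6 1,6,6-trimethylcyclohept-1-ene
Conditions: Grubbs II (2 mol%), CH2Cl2 (0.02 M), 40 °C
Reagents that add atoms: none
Why: Ring-closing metathesis between the terminal and the 1,1-disubstituted alkene should close the trisubstituted seven-membered ring, helped by the gem-dimethyl group and driven by loss of ethene; no stereocentre is formed.

Step 4
Reactants: 6 1,6,6-trimethylcyclohept-1-ene
Product: 7 (1R,7S)-1,3,3-trimethyl-8-oxabicyclo[5.1.0]octane
Conditions: ent-Shi ketone (1,2:4,5-di-O-isopropylidene-β-L-erythro-2,3-hexodiulo-2,6-pyranose, 30 mol%), Oxone, K2CO3, Bu4NHSO4, MeCN/DMM/aq. buffer (pH 10.5), 0 °C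
Reagents that add atoms: Oxone (potassium peroxymonosulfate), [K+].[O-]S(=O)(=O)OO
Why: Shi asymmetric epoxidation of a trisubstituted cycloalkene by the chiral dioxirane through the spiro transition state; both epoxide carbons are set by the catalyst, and the L-configured ketone is chosen because the model (the D-ketone attacks the face leading to the 1S,7R oxide) then predicts (1R,7S)-7.

Step 5
Reactants: 7 (1R,7S)-1,3,3-trimethyl-8-oxabicyclo[5.1.0]octane
Product: 8 (1S)-1,3,3-trimethylcyclohexane-1-carbaldehyde
Conditions: MABR (methylaluminium bis(4-bromo-2,6-di-tert-butylphenoxide), 20 mol%), CH2Cl2, −78 → −20 °C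
Reagents that add atoms: none
Why: The bulky, oxophilic, non-nucleophilic aluminium Lewis acid binds the epoxide oxygen and weakens its bond to the tertiary carbon C1; as positive charge builds there, the ring bond C7–C6, anti to the breaking C1–O bond, migrates from C7 to C1 and the oxygen stays on C7 as the aldehyde (Meinwald/semipinacol rearrangement of a trisubstituted epoxide, the type that contracts 1-methylcyclohexene oxide to 1-methylcyclopentanecarbaldehyde). The six-membered ring (C1–C6 of the oxabicycle) is closed by this suprafacial 1,2-alkyl shift, a 7→6 ring contraction in which C7 is extruded as the formyl carbon, not by a Baldwin-type cyclisation. The new quaternary stereocentre is controlled by the epoxide: migration occurs with inversion at C1, so (1R,7S)-7 should give (S)-8, while C7 loses its stereochemistry. The step needs regioselective opening at C1, secured by the methyl group that makes C1 the only tertiary epoxide carbon, and carbon migration in preference to the competing 1,2-hydride shift to a cycloheptanone, favoured by the bulky aluminium phenoxide and by the strain released on going from seven to six. A Lewis acid without a nucleophilic counter-ion also avoids a halohydrin pathway, which would deliver the quaternary centre with the opposite sense.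

Step 6
Reactants: 8 (1S)-1,3,3-trimethylcyclohexane-1-carbaldehyde
Product: 9 1-[(1S)-1,3,3-trimethylcyclohexyl]ethan-1-ol
Conditions: MeMgBr, Et2O, 0 °C; aq. NH4Cl
Reagents that add atoms: methylmagnesium bromide, C[Mg]Br
Why: Grignard 1,2-addition to a non-enolisable aldehyde; the carbinol centre forms without control and is erased in step 7.

Step 7
Reactants: 9 1-[(1S)-1,3,3-trimethylcyclohexyl]ethan-1-ol
Product: 10 1-[(1S)-1,3,3-trimethylcyclohexyl]ethan-1-one
Conditions: Dess–Martin periodinane, NaHCO3, CH2Cl2, rt
Reagents that add atoms: none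
Why: Dess–Martin oxidation of a secondary alcohol under buffered conditions; the quaternary centre cannot epimerise.

Step 8
Reactants: 11 (2R)-4-methoxy-2-methyl-4-oxobutanoic acid
Product: 12 1-tert-butyl 4-methyl (2R)-2-methylbutanedioate
Conditions: t-BuOC(=NH)CCl3, BF3·OEt2 (cat.), CH2Cl2/cyclohexane, rt
Reagents that add atoms: tert-butyl 2,2,2-trichloroacetimidate, CC(C)(C)OC(=N)C(Cl)(Cl)Cl
Why: Acid-catalysed O-tert-butylation of the free acid with the trichloroacetimidate leaves the methyl ester and the chiral-pool α-stereocentre (the later side-chain centre) untouched.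

Step 9
Reactants: 12 1-tert-butyl 4-methyl (2R)-2-methylbutanedioate
Product: 14 tert-butyl (2R)-2-methyl-4-oxohex-5-enoate, via Weinreb amide 13 (not isolated)
Conditions: MeNHOMe·HCl, i-PrMgCl, THF, −20 °C; then CH2=CHMgBr, −20 → 0 °C; inverse quench into cold 1 M HCl
Reagents that add atoms: vinylmagnesium bromide, C=C[Mg]Br
Why: Weinreb ketone synthesis in one pot: the magnesium amide attacks only the unhindered methyl ester, and the chelated tetrahedral intermediate formed with vinylmagnesium bromide stops at the ketone, the hindered tert-butyl ester and its α-centre staying intact.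

Step 10
Reactants: 10 1-[(1S)-1,3,3-trimethylcyclohexyl]ethan-1-one; 14 tert-butyl (2R)-2-methyl-4-oxohex-5-enoate
Product: 16 tert-butyl (2R)-2-methyl-4,8-dioxo-8-[(1S)-1,3,3-trimethylcyclohexyl]octanoate, via silyl enol ether 15 (not isolated)
Conditions: 10, TMSOTf, Et3N, CH2Cl2, 0 °C; then 14, Sc(OTf)3 (5 mol%), CH2Cl2, −78 → −20 °C; 1 M HCl/THF
Reagents that add atoms: none
Why: Mukaiyama–Michael addition: ketone 10 can enolise on one side only, so silyl enol ether 15 is a single regioisomer, and its CH2 terminus adds to the β-carbon of the Lewis-acid-activated vinyl ketone; no new stereocentre is formed.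

Step 11
Reactants: 16 tert-butyl (2R)-2-methyl-4,8-dioxo-8-[(1S)-1,3,3-trimethylcyclohexyl]octanoate
Product: 17 tert-butyl (2R)-2-{6-oxo-2-[(1S)-1,3,3-trimethylcyclohexyl]cyclohex-1-en-1-yl}propanoate
Conditions: pyrrolidine, AcOH, toluene, 90 °C; 1 M HCl wash
Reagents that add atoms: none
Why: Intramolecular aldol condensation (the cyclodehydration half of a Robinson annulation) via the enamine at the methylene between the chain ketone and the ester branch, the only mode that gives a six-membered ring; attack on a ketone flanked by a quaternary carbon to give a tetrasubstituted enone is the same closure that forms 5-methyl Wieland–Miescher-type enones, and buffered amine catalysis should not touch the ester α-centre.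

Step 12
Reactants: 17 tert-butyl (2R)-2-{6-oxo-2-[(1S)-1,3,3-trimethylcyclohexyl]cyclohex-1-en-1-yl}propanoate
Product: 19 tert-butyl (2R)-2-{(5S)-5-(hydroxymethyl)-6-oxo-2-[(1S)-1,3,3-trimethylcyclohexyl]cyclohex-1-en-1-yl}propanoate, via silyl dienol ether 18 (not isolated)
Conditions: TMSOTf (1.2 equiv), Et3N, CH2Cl2, −78 → 0 °C; then aq. HCHO, Sc(OTf)3 (10 mol%), one antipode of 6,6′-bis(1-hydroxy-2,2-dimethylpropyl)-2,2′-bipyridine (12 mol%), DME/H2O 9:1, −20 °C
Reagents that add atoms: formaldehyde, C=O
Why: Soft enolisation should give the 2-silyloxydiene on the C6 side (a linear dienol ether would need a planar 2,3-disubstituted diene beside the quaternary group), and the catalytic asymmetric Mukaiyama aldol with aqueous formaldehyde then sets C6 (C5 in the name) under catalyst control, the ligand antipode being chosen for the S configuration because the existing centres are too remote to bias the face.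

Step 13
Reactants: 19 tert-butyl (2R)-2-{(5S)-5-(hydroxymethyl)-6-oxo-2-[(1S)-1,3,3-trimethylcyclohexyl]cyclohex-1-en-1-yl}propanoate
Product: 20 (2R)-2-{(5S)-5-[(formyloxy)methyl]-6-oxo-2-[(1S)-1,3,3-trimethylcyclohexyl]cyclohex-1-en-1-yl}propanoic acid
Conditions: HCO2H (98%), rt
Reagents that add atoms: formic acid, O=CO
Why: Neat formic acid formylates the primary alcohol (Fischer esterification) and cleaves the tert-butyl ester by loss of isobutene in one operation; in the absence of base the β-acyloxy ketone should neither eliminate by E1cB nor epimerise through an enolate.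

**Compound list**

1 | mesityl oxide (4-methylpent-3-en-2-one) | CC(=O)C=C(C)C | starting material
2 | 5-bromopent-1-ene | C=CCCCBr | starting material
3 | pent-4-enylmagnesium bromide | C=CCCC[Mg]Br | intermediate (not isolated)
4 | 4,4-dimethylnon-8-en-2-one | CC(=O)CC(C)(C)CCCC=C | intermediate
5 | 2,4,4-trimethylnona-1,8-diene | C=C(C)CC(C)(C)CCCC=C | intermediate
6 | 1,6,6-trimethylcyclohept-1-ene | CC1=CCCCC(C)(C)C1 | intermediate
7 | (1R,7S)-1,3,3-trimethyl-8-oxabicyclo[5.1.0]octane | C[C@]12O[C@H]1CCCC(C)(C)C2 | intermediate
8 | (1S)-1,3,3-trimethylcyclohexane-1-carbaldehyde | O=C[C@@]1(C)CCCC(C)(C)C1 | intermediate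
9 | 1-[(1S)-1,3,3-trimethylcyclohexyl]ethan-1-ol (both carbinol epimers) | CC(O)[C@@]1(C)CCCC(C)(C)C1 | intermediate
10 | 1-[(1S)-1,3,3-trimethylcyclohexyl]ethan-1-one | CC(=O)[C@@]1(C)CCCC(C)(C)C1 | intermediate
11 | (2R)-4-methoxy-2-methyl-4-oxobutanoic acid | C[C@@H](C(=O)O)CC(=O)OC | starting material
12 | 1-tert-butyl 4-methyl (2R)-2-methylbutanedioate | C[C@@H](C(=O)OC(C)(C)C)CC(=O)OC | intermediate
13 | tert-butyl (2R)-4-[methoxy(methyl)amino]-2-methyl-4-oxobutanoate | C[C@@H](C(=O)OC(C)(C)C)CC(=O)N(C)OC | intermediate (not isolated)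
14 | tert-butyl (2R)-2-methyl-4-oxohex-5-enoate | C[C@@H](C(=O)OC(C)(C)C)CC(=O)C=C | intermediate
15 | trimethyl({1-[(1S)-1,3,3-trimethylcyclohexyl]ethenyl}oxy)silane | C=C(O[Si](C)(C)C)[C@@]1(C)CCCC(C)(C)C1 | intermediate (not isolated)
16 | tert-butyl (2R)-2-methyl-4,8-dioxo-8-[(1S)-1,3,3-trimethylcyclohexyl]octanoate | C[C@@H](C(=O)OC(C)(C)C)CC(=O)CCCC(=O)[C@@]1(C)CCCC(C)(C)C1 | intermediate
17 | tert-butyl (2R)-2-{6-oxo-2-[(1S)-1,3,3-trimethylcyclohexyl]cyclohex-1-en-1-yl}propanoate | C[C@@H](C(=O)OC(C)(C)C)C1=C([C@@]2(C)CCCC(C)(C)C2)CCCC1=O | intermediate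
18 | tert-butyl (2R)-2-{2-[(1S)-1,3,3-trimethylcyclohexyl]-6-[(trimethylsilyl)oxy]cyclohexa-1,5-dien-1-yl}propanoate | C[C@@H](C(=O)OC(C)(C)C)C1=C([C@@]2(C)CCCC(C)(C)C2)CCC=C1O[Si](C)(C)C | intermediate (not isolated)
19 | tert-butyl (2R)-2-{(5S)-5-(hydroxymethyl)-6-oxo-2-[(1S)-1,3,3-trimethylcyclohexyl]cyclohex-1-en-1-yl}propanoate | C[C@@H](C(=O)OC(C)(C)C)C1=C([C@@]2(C)CCCC(C)(C)C2)CC[C@@H](CO)C1=O | intermediate
20 | (2R)-2-{(5S)-5-[(formyloxy)methyl]-6-oxo-2-[(1S)-1,3,3-trimethylcyclohexyl]cyclohex-1-en-1-yl}propanoic acid | C[C@@H](C(=O)O)C1=C([C@@]2(C)CCCC(C)(C)C2)CC[C@@H](COC=O)C1=O | target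

**Step count.** 13 steps in total. The longest linear sequence is 11 steps (steps 1–7 and 10–13); steps 8–9 make the side-chain fragment 14.

**Steps most likely to fail**

Step 5. The ring contraction may lose to a 1,2-hydride shift that gives a trimethylcycloheptanone, or the stereochemical transfer may erode if the tertiary cation lives long enough to rotate before the shift. The fallback sets out from alkene 6 and returns at ketone 10, replacing the direct rearrangement by a halohydrin semipinacol. Alkene 6 is epoxidised with the D-fructose-derived ketone to the enantiomeric epoxide (1S,7R)-1,3,3-trimethyl-8-oxabicyclo[5.1.0]octane F1. HCl in Et2O opens it at the tertiary carbon with inversion to the trans-chlorohydrin (1R,2R)-2-chloro-2,4,4-trimethylcycloheptan-1-ol F2, which Dess–Martin oxidation converts to (2R)-2-chloro-2,4,4-trimethylcycloheptan-1-one F3. Addition of MeMgBr gives the bromomagnesium alkoxide of (2R)-2-chloro-1,2,4,4-tetramethylcycloheptan-1-ol F4. On warming in benzene the ring CH2 anti to the C–Cl bond should migrate with displacement of chloride (semipinacol ring contraction of the halohydrin salt), giving 10 directly. Two inversions at the tertiary carbon replace the single one of step 5, which is why the enantiomeric epoxide is used.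

Step 12. Facial selectivity at C6 may be poor on this unprecedented diene, and protodesilylation of 18 back to 17 may compete in the aqueous medium. The fallback sets out from 17 and returns at 19, giving up catalyst control in favour of separation and recycling. Silyl dienol ether 18 is treated with aqueous formaldehyde and an achiral lanthanide triflate (Yb(OTf)3, THF/H2O), which should give 19 together with its C5 epimer tert-butyl (2R)-2-{(5R)-5-(hydroxymethyl)-6-oxo-2-[(1S)-1,3,3-trimethylcyclohexyl]cyclohex-1-en-1-yl}propanoate F5. The two diastereomers are separated by chromatography, and F5 is returned to the mixture by brief base-induced epimerisation at C5 (cat. DBU, CH2Cl2, 0 °C) and separated again.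

Step 13. During the hours needed to cleave the tert-butyl ester, acid-catalysed enolisation may epimerise C5, or formic acid may be lost from the β-acyloxy ketone to give the 6-methylene enone. The fallback sets out from 17 and returns at 20, freeing the acid before the sensitive centre exists and formylating last under non-acidic conditions. TFA/CH2Cl2 converts 17 into (2R)-2-{6-oxo-2-[(1S)-1,3,3-trimethylcyclohexyl]cyclohex-1-en-1-yl}propanoic acid F6. TMSOTf (2.3 equiv)/Et3N then gives trimethylsilyl (2R)-2-{2-[(1S)-1,3,3-trimethylcyclohexyl]-6-[(trimethylsilyl)oxy]cyclohexa-1,5-dien-1-yl}propanoate F7, which is hydroxymethylated under the conditions of step 12. The aqueous medium also cleaves the silyl ester, giving (2R)-2-{(5S)-5-(hydroxymethyl)-6-oxo-2-[(1S)-1,3,3-trimethylcyclohexyl]cyclohex-1-en-1-yl}propanoic acid F8. Acetic formic anhydride and pyridine in CH2Cl2 at −20 °C, followed by aqueous work-up to hydrolyse any mixed anhydride, should then give 20.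

**Further compounds**

F1 | step 5 | (1S,7R)-1,3,3-trimethyl-8-oxabicyclo[5.1.0]octane | C[C@@]12O[C@@H]1CCCC(C)(C)C2
F2 | step 5 | (1R,2R)-2-chloro-2,4,4-trimethylcycloheptan-1-ol | C[C@@]1(Cl)CC(C)(C)CCC[C@H]1O
F3 | step 5 | (2R)-2-chloro-2,4,4-trimethylcycloheptan-1-one | C[C@@]1(Cl)CC(C)(C)CCCC1=O
F4 | step 5 | (2R)-2-chloro-1,2,4,4-tetramethylcycloheptan-1-ol (formed as its bromomagnesium alkoxide, C1 not defined) | C[C@@]1(Cl)CC(C)(C)CCCC1(C)O
F5 | step 12 | tert-butyl (2R)-2-{(5R)-5-(hydroxymethyl)-6-oxo-2-[(1S)-1,3,3-trimethylcyclohexyl]cyclohex-1-en-1-yl}propanoate | C[C@@H](C(=O)OC(C)(C)C)C1=C([C@@]2(C)CCCC(C)(C)C2)CC[C@H](CO)C1=O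
F6 | step 13 | (2R)-2-{6-oxo-2-[(1S)-1,3,3-trimethylcyclohexyl]cyclohex-1-en-1-yl}propanoic acid | C[C@@H](C(=O)O)C1=C([C@@]2(C)CCCC(C)(C)C2)CCCC1=O
F7 | step 13 | trimethylsilyl (2R)-2-{2-[(1S)-1,3,3-trimethylcyclohexyl]-6-[(trimethylsilyl)oxy]cyclohexa-1,5-dien-1-yl}propanoate | C[C@@H](C(=O)O[Si](C)(C)C)C1=C([C@@]2(C)CCCC(C)(C)C2)CCC=C1O[Si](C)(C)C
F8 | step 13 | (2R)-2-{(5S)-5-(hydroxymethyl)-6-oxo-2-[(1S)-1,3,3-trimethylcyclohexyl]cyclohex-1-en-1-yl}propanoic acid | C[C@@H](C(=O)O)C1=C([C@@]2(C)CCCC(C)(C)C2)CC[C@@H](CO)C1=O
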